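**Retrosynthetic overview**

1. Dioxepine ring (formed last): the C5–O bond comes from anti, 7-endo opening of a 5,6-epoxide at the vinylogously benzylic C5 by the 7-OH of the lower chromone; the epoxide comes from a C5=C6 alkene.
2. C7–O bond and C8–OH: Rh-catalysed ring opening (run as a kinetic resolution) of a racemic pyranone-fused 7-oxanorbornadiene by the 6-OH of a 7-O-protected 6,7-dihydroxy-2-phenethylchromone.
3. Pyranone-fused 7-oxanorbornadiene (ring A plus upper pyranone): Favorskii ring contraction of a trichloro-8-oxabicyclo[3.2.1]octenone, terminated by the enolate of 4-(4-methoxyphenyl)butan-2-one, then O-cyclisation. The bicyclic ketone comes from furan + tetrachloroacetone ([4+3]); the ketone from anisole + methyl vinyl ketone.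
4. Lower chromone: p-benzoquinone → triacetoxybenzene → trihydroxyacetophenone → Claisen/cyclodehydration with 3-phenylpropanoyl chloride (acid from acetic acid + benzyl bromide).
5. Ring order: seven-membered oxabicyclic ketone → contracted to ring A with pyranone A; chromone B made separately; dioxepine closed last.

Assumption 1: ring A is drawn with C4a→C5→C6→C7→C8→C8a clockwise; the target then has 5-O up, 6-OH down, 7-O up, 8-OH down, i.e. (5R,6S,7R,8S).
Assumption 2: (R,S)-PPF-P(t-Bu)2 is taken as the Josiphos enantiomer matched to (5R,8S)-9; if a test run shows the opposite, its mirror image is used.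

**Route**

Step 1
Reactants: 1 anisole; 2 methyl vinyl ketone (but-3-en-2-one)
Product: 3 4-(4-methoxyphenyl)butan-2-one
Conditions: Sc(OTf)3 (5 mol %), anisole (5 equiv), MeNO2, 25 °C
Reagents that add atoms: none
Why: Lewis-acid-catalysed Friedel–Crafts conjugate addition (hydroarylation of an enone); OMe directs para and excess anisole suppresses dialkylation; no stereocentre.

Step 2
Reactants: 4 furan; 5 1,1,3,3-tetrachloropropan-2-one
Product: 6 rac-2,2,4-trichloro-8-oxabicyclo[3.2.1]oct-6-en-3-one (C4 epimers)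
Conditions: Et3N (1.05 equiv), furan (5 equiv), CF3CH2OH, 0 → 25 °C
Reagents that add atoms: none
Why: Föhlisch-type [4+3] cycloaddition; dehydrochlorination of 5 in trifluoroethanol in the presence of furan gives the bridged cycloheptenone; it is racemic, and the C4 configuration is irrelevant because C4 becomes sp2 later.

Step 3
Reactants: 6 rac-2,2,4-trichloro-8-oxabicyclo[3.2.1]oct-6-en-3-one; 3 4-(4-methoxyphenyl)butan-2-one
Product: 9 rac-(5R,8S)-2-[2-(4-methoxyphenyl)ethyl]-5,8-dihydro-4H-5,8-epoxychromen-4-one, via dichlorocyclopropanone 7 (not isolated), via chlorovinyl diketone 8 (not isolated)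
Conditions: 3 (1.1 equiv), LiHMDS (3.3 equiv), THF, –78 °C; then 6, –78 → 0 °C; aq NH4Cl
Reagents that add atoms: none
Why: Proposed new method: a Favorskii ring contraction in which a ketone enolate, not an alkoxide, opens the cyclopropanone. Base removes H-4 of 6 and chloride loss gives 7; the methyl-side lithium enolate of 3 adds to its C=O, and ring opening with loss of a second chloride gives the β-chlorovinyl 1,3-diketone 8 (cycloheptenone → six-membered ring A with the former C=O carbon exocyclic as C4); the diketonate oxygen then displaces the vinylic chloride by addition–elimination to close the γ-pyrone. The closest known reactions are the Favorskii rearrangement of α,α,α'-trihalo ketones to β-haloacrylates with alkoxide or hydroxide, and γ-pyrone closure of β-chlorovinyl 1,3-diketones; the product is racemic with the bridgeheads necessarily cis.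

Step 4
Reactants: 10 acetic acid; 11 benzyl bromide
Product: 12 3-phenylpropanoic acid
Conditions: LDA (2.2 equiv), THF–DMPU, 0 °C; then 11, 0 → 25 °C; aq HCl
Reagents that add atoms: none
Why: C-alkylation of the acetic acid dianion (carboxylate enolate alkylation).

Step 5
Reactants: 13 p-benzoquinone; 14 acetic anhydride
Product: 15 benzene-1,2,4-triyl triacetate
Conditions: Ac2O (excess, also solvent), H2SO4 (cat.), 40–50 °C
Reagents that add atoms: acetic anhydride (second equivalent), CC(=O)OC(C)=O
Why: Thiele–Winter acetoxylation: conjugate addition of acetate to the O-acylated quinone, enolisation and peracetylation; the quinone takes up two molecules of acetic anhydride and releases one of acetic acid.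

Step 6
Reactants: 15 benzene-1,2,4-triyl triacetate
Product: 16 1-(2,4,5-trihydroxyphenyl)ethan-1-one
Conditions: ZnCl2, AcOH, 140 °C; then H2O, 60 °C
Reagents that add atoms: none
Why: Fries rearrangement (Nencki conditions); the acetyl enters the position ortho/para to two oxygens, and the remaining aryl acetates are hydrolysed on aqueous work-up.

Step 7
Reactants: 16 1-(2,4,5-trihydroxyphenyl)ethan-1-one; 12 3-phenylpropanoic acid
Product: 19 6,7-dihydroxy-2-(2-phenylethyl)-4H-chromen-4-one, via 3-phenylpropanoyl chloride 17 (not isolated), via aryl 1,3-diketone 18 (not isolated)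
Conditions: 12, (COCl)2, DMF (cat.), CH2Cl2, 25 °C; 16, LiHMDS (5 equiv), THF, –78 → –20 °C, then 17; then AcOH, H2SO4 (cat.), 95 °C
Reagents that add atoms: none
Why: Claisen-type C-acylation of the polylithiated hydroxyacetophenone enolate (Cushman procedure), then acid-catalysed cyclodehydration of the 1,3-diketone to the chromone.

Step 8
Reactants: 19 6,7-dihydroxy-2-(2-phenylethyl)-4H-chromen-4-one
Product: 20 6-hydroxy-2-(2-phenylethyl)-7-[2-(trimethylsilyl)ethoxy]-4H-chromen-4-one
Conditions: Me3SiCH2CH2OH (1.05 equiv), PPh3, DIAD, THF, 0 → 25 °C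
Reagents that add atoms: 2-(trimethylsilyl)ethanol, C[Si](C)(C)CCO
Why: Mitsunobu etherification; the 7-OH (para-conjugated to the C4 carbonyl, the more acidic phenol) reacts selectively, and an ether cannot migrate to O6.

Step 9
Reactants: 9 rac-(5R,8S)-2-[2-(4-methoxyphenyl)ethyl]-5,8-dihydro-4H-5,8-epoxychromen-4-one (2.2 equiv of racemate; only the (5R,8S)-enantiomer is consumed); 20 6-hydroxy-2-(2-phenylethyl)-7-[2-(trimethylsilyl)ethoxy]-4H-chromen-4-one
Product: 21 (7R,8S)-8-hydroxy-2-[2-(4-methoxyphenyl)ethyl]-7-({4-oxo-2-(2-phenylethyl)-7-[2-(trimethylsilyl)ethoxy]-4H-chromen-6-yl}oxy)-7,8-dihydro-4H-chromen-4-one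
Conditions: [Rh(cod)Cl]2 (2.5 mol %), (R,S)-PPF-P(t-Bu)2 (6 mol %), THF, 60 °C; the unreacted (5S,8R)-enantiomer of 9 is separated by chromatography
Reagents that add atoms: none
Why: Lautens Rh(I)-catalysed asymmetric ring opening of an oxabicyclic alkene, run as a kinetic resolution. Rh inserts into the C5–O bond (the bridgehead whose positive charge is stabilised by the ring oxygen through C4a=C8a), and the phenol attacks C7 anti (SN2') to give the 7,8-trans product; the matched (5R,8S)-enantiomer gives 7R (new) and 8S (retained), and the (5S,8R)-enantiomer is left behind.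

Step 10
Reactants: 21 (7R,8S)-TMSE ether
Product: 22 (7R,8S)-8-hydroxy-7-{[7-hydroxy-4-oxo-2-(2-phenylethyl)-4H-chromen-6-yl]oxy}-2-[2-(4-methoxyphenyl)ethyl]-7,8-dihydro-4H-chromen-4-one
Conditions: TBAF (1.5 equiv), THF, 0 → 25 °C; then AcOH to pH 6–7
Reagents that add atoms: none
Why: Fluoride-induced β-elimination of the 2-(trimethylsilyl)ethyl aryl ether; the near-neutral conditions avoid acid-promoted aromatisation of the dihydrochromone, and no stereocentre is touched.

Step 11
Reactants: 22 (7R,8S)-phenol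
Product: 24 (+)-4'-methoxyaquisinenone G (5R,6S,7R,8S), via epoxide 23 (not isolated)
Conditions: DMDO (1.05 equiv), acetone–CH2Cl2, –40 °C; then PPTS (5 mol %), –40 → 0 °C
Reagents that add atoms: dimethyldioxirane, CC1(C)OO1
Why: Epoxidation of the electron-rich C5=C6 alkene anti to the allylic 7-aryloxy group (and syn to the 8-OH) gives the lower-face 5,6-epoxide 23; the 7'-OH then opens it anti at the vinylogously benzylic C5 (7-endo epoxide opening), setting C5 (R, O up) and C6 (S, OH down).

**Compound list**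

1 | anisole | COc1ccccc1 | starting material
2 | methyl vinyl ketone | CC(=O)C=C | starting material
3 | 4-(4-methoxyphenyl)butan-2-one | COc1ccc(CCC(C)=O)cc1 | intermediate
4 | furan | c1ccoc1 | starting material
5 | 1,1,3,3-tetrachloropropan-2-one | O=C(C(Cl)Cl)C(Cl)Cl | starting material
6 | rac-2,2,4-trichloro-8-oxabicyclo[3.2.1]oct-6-en-3-one (C4 epimers) | O=C1C(Cl)C2C=CC(O2)C1(Cl)Cl | intermediate
7 | 2,4-dichloro-8-oxatricyclo[3.2.1.0(2,4)]oct-6-en-3-one (racemic) | O=C1C2(Cl)C3C=CC(O3)C12Cl | intermediate (not isolated)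
8 | 1-(3-chloro-7-oxabicyclo[2.2.1]hepta-2,5-dien-2-yl)-5-(4-methoxyphenyl)pentane-1,3-dione (racemic) | COc1ccc(CCC(=O)CC(=O)C2=C(Cl)C3C=CC2O3)cc1 | intermediate (not isolated)
9 | rac-(5R,8S)-2-[2-(4-methoxyphenyl)ethyl]-5,8-dihydro-4H-5,8-epoxychromen-4-one (racemate; the (5R,8S)-enantiomer shown is carried on) | COc1ccc(CCc2cc(=O)c3c(o2)[C@@H]2C=C[C@H]3O2)cc1 | intermediate
10 | acetic acid | CC(=O)O | starting material
11 | benzyl bromide | BrCc1ccccc1 | starting material
12 | 3-phenylpropanoic acid | OC(=O)CCc1ccccc1 | intermediate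
13 | p-benzoquinone | O=C1C=CC(=O)C=C1 | starting material
14 | acetic anhydride | CC(=O)OC(C)=O | starting material
15 | benzene-1,2,4-triyl triacetate | CC(=O)Oc1ccc(OC(C)=O)c(OC(C)=O)c1 | intermediate
16 | 1-(2,4,5-trihydroxyphenyl)ethan-1-one | CC(=O)c1cc(O)c(O)cc1O | intermediate
17 | 3-phenylpropanoyl chloride | O=C(Cl)CCc1ccccc1 | intermediate (not isolated)
18 | 5-phenyl-1-(2,4,5-trihydroxyphenyl)pentane-1,3-dione | O=C(CCc1ccccc1)CC(=O)c1cc(O)c(O)cc1O | intermediate (not isolated)
19 | 6,7-dihydroxy-2-(2-phenylethyl)-4H-chromen-4-one | O=c1cc(CCc2ccccc2)oc2cc(O)c(O)cc12 | intermediate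
20 | 6-hydroxy-2-(2-phenylethyl)-7-[2-(trimethylsilyl)ethoxy]-4H-chromen-4-one | O=c1cc(CCc2ccccc2)oc2cc(OCC[Si](C)(C)C)c(O)cc12 | intermediate
21 | (7R,8S)-8-hydroxy-2-[2-(4-methoxyphenyl)ethyl]-7-({4-oxo-2-(2-phenylethyl)-7-[2-(trimethylsilyl)ethoxy]-4H-chromen-6-yl}oxy)-7,8-dihydro-4H-chromen-4-one | COc1ccc(CCc2cc(=O)c3c(o2)[C@@H](O)[C@H](Oc2cc4c(=O)cc(CCc5ccccc5)oc4cc2OCC[Si](C)(C)C)C=C3)cc1 | intermediate
22 | (7R,8S)-8-hydroxy-7-{[7-hydroxy-4-oxo-2-(2-phenylethyl)-4H-chromen-6-yl]oxy}-2-[2-(4-methoxyphenyl)ethyl]-7,8-dihydro-4H-chromen-4-one | COc1ccc(CCc2cc(=O)c3c(o2)[C@@H](O)[C@H](Oc2cc4c(=O)cc(CCc5ccccc5)oc4cc2O)C=C3)cc1 | intermediate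
23 | (5S,6S,7S,8S)-5,6-epoxide of 22 (epoxide oxygen trans to the 7-aryloxy group, cis to 8-OH) | COc1ccc(CCc2cc(=O)c3c(o2)[C@@H](O)[C@H](Oc2cc4c(=O)cc(CCc5ccccc5)oc4cc2O)[C@H]2O[C@@H]32)cc1 | intermediate (not isolated)
24 | (+)-4'-methoxyaquisinenone G, (5R,6S,7R,8S) | COc1ccc(CCc2cc(=O)c3c(o2)[C@@H](O)[C@@H]2Oc4cc5c(=O)cc(CCc6ccccc6)oc5cc4O[C@H]3[C@@H]2O)cc1 | target

**Step count and risk**

Total steps: 11. Longest linear sequence: 7 (steps 5, 6, 7, 8, 9, 10, 11, from p-benzoquinone).

Three steps most likely to fail: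

Step 3 (the proposed new enolate-terminated Favorskii contraction). The risks are halophilic attack or aldol addition of the enolate on 6, and C- versus O-closure of 8. The fallback uses known chemistry and sets out from 6. A conventional Favorskii rearrangement with aqueous NaOH, known for α,α,α'-trihalo ketones, gives 3-chloro-7-oxabicyclo[2.2.1]hepta-2,5-diene-2-carboxylic acid F1. Oxalyl chloride converts it into 3-chloro-7-oxabicyclo[2.2.1]hepta-2,5-diene-2-carbonyl chloride F2. C-acylation of the kinetic, methyl-side lithium enolate of ketone 3 (LDA, THF, –78 °C, two equivalents of enolate) with F2 gives diketone 8, where the route is rejoined, and DBU closes 8 to 9.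

Step 9 (kinetic resolution during ring opening). The risk is a low selectivity factor on this unsymmetrical, hetero-fused oxabicycle, or opening of the mismatched enantiomer at the other bridgehead. The fallback sets out from 9 and 20: ring opening with the achiral catalyst [Rh(cod)Cl]2/DPPF gives 21 together with its mirror image, (7S,8R)-8-hydroxy-2-[2-(4-methoxyphenyl)ethyl]-7-({4-oxo-2-(2-phenylethyl)-7-[2-(trimethylsilyl)ethoxy]-4H-chromen-6-yl}oxy)-7,8-dihydro-4H-chromen-4-one F3, which is removed by preparative chiral SFC. The route is rejoined at 21.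

Step 11 (epoxidation and 7-endo closure). The risks are the wrong epoxide face, 6-exo opening at C6, and aromatisation. The fallback sets out from 22: Upjohn dihydroxylation (OsO4 cat., NMO, acetone–H2O) from the face anti to the 7-aryloxy group gives (5S,6S,7R,8S)-5,6,8-trihydroxy-7-{[7-hydroxy-4-oxo-2-(2-phenylethyl)-4H-chromen-6-yl]oxy}-2-[2-(4-methoxyphenyl)ethyl]-5,6,7,8-tetrahydro-4H-chromen-4-one F4. Catalytic Sc(OTf)3 in MeCN then ionises the vinylogously benzylic C5–OH, and the 7'-OH captures the cation on the only face the tether allows (SN1 cyclodehydration), so the route comes back at 24.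

**Further compounds**

F1 | step 3 | 3-chloro-7-oxabicyclo[2.2.1]hepta-2,5-diene-2-carboxylic acid (racemic) | OC(=O)C1=C(Cl)C2C=CC1O2
F2 | step 3 | 3-chloro-7-oxabicyclo[2.2.1]hepta-2,5-diene-2-carbonyl chloride (racemic) | O=C(Cl)C1=C(Cl)C2C=CC1O2
F3 | step 9 | (7S,8R)-8-hydroxy-2-[2-(4-methoxyphenyl)ethyl]-7-({4-oxo-2-(2-phenylethyl)-7-[2-(trimethylsilyl)ethoxy]-4H-chromen-6-yl}oxy)-7,8-dihydro-4H-chromen-4-one | COc1ccc(CCc2cc(=O)c3c(o2)[C@H](O)[C@@H](Oc2cc4c(=O)cc(CCc5ccccc5)oc4cc2OCC[Si](C)(C)C)C=C3)cc1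
F4 | step 11 | (5S,6S,7R,8S)-5,6,8-trihydroxy-7-{[7-hydroxy-4-oxo-2-(2-phenylethyl)-4H-chromen-6-yl]oxy}-2-[2-(4-methoxyphenyl)ethyl]-5,6,7,8-tetrahydro-4H-chromen-4-one | COc1ccc(CCc2cc(=O)c3c(o2)[C@@H](O)[C@H](Oc2cc4c(=O)cc(CCc5ccccc5)oc4cc2O)[C@@H](O)[C@H]3O)cc1
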